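**Retrosynthetic overview**

1. The strategy rests on the benzene ring with three contiguous oxygens at C3 (OH), C4 (OH) and C5 (OMe) and the chain at C1. C5, C4 and C3 come from the carbonyl carbon and the two alkoxy carbons of a squaric ester, C2 from the sp3 ring carbon of a cyclobutenone, and C1 and C6 from a 1,1-disubstituted vinyl group that carries the stearoyloxypropyl chain.
2. Key disconnection: the arene C5–C6 bond, back through a dienylketene to a 4-alkenyl-2,3-diisopropoxycyclobutenone. The benzene ring is the only ring formed, and it is formed in that step.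
3. The cyclobutenone C4–alkenyl bond is made by Stille coupling of a 4-chlorocyclobutenone (diisopropyl squarate, mono-reduction, chlorination) with a 2-stannyl-1-alkene (pent-4-yn-1-ol, stannylcupration, stearoylation).
4. End game: methylation of the single phenol (the former ketene oxygen, C5), then removal of both isopropyl ethers with BCl3.

Key step: step 6

Assumption: the target has no stereocentre. Compounds 7 to 10 have one stereocentre at C4 of the cyclobutenone, are made and used as racemates (one enantiomer drawn in the SMILES), and this centre disappears in step 6. Arene positions are numbered as in the target (C1 chain, C3 and C4 hydroxyl, C5 methoxyl).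

**Route**

Step 1
Reactants: 1 pent-4-yn-1-ol
Product: 3 4-(trimethylstannyl)pent-4-en-1-ol, via alkenylcopper adduct 2 (not isolated)
Conditions: Me3SnSnMe3, MeLi, THF, –20 °C; CuBr·SMe2, –78 °C (2 equiv of Me3SnCu·SMe2); then 1, MeOH (60 equiv), –63 °C, 12 h; aq. NH4Cl/NH3
Reagents that add atoms: hexamethylditin, C[Sn](C)(C)[Sn](C)(C)C
Why: Stannylcupration of a terminal alkyne with Me3SnCu·SMe2 is a reversible syn-addition that places tin on the internal carbon and copper on the terminal one, and the methanol present protonates alkenylcopper 2 as it forms, so the 2-stannyl-1-alkene should be the main regioisomer with the free hydroxyl tolerated.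

Step 2
Reactants: 3 4-(trimethylstannyl)pent-4-en-1-ol; 4 stearoyl chloride
Product: 5 4-(trimethylstannyl)pent-4-en-1-yl stearate
Conditions: pyridine, DMAP (cat.), CH2Cl2, 0 °C to rt
Reagents that add atoms: none
Why: Acylation of the primary alcohol by the acid chloride under nucleophilic catalysis, with pyridine buffering the HCl so that the acid-labile alkenylstannane is not protodestannylated.

Step 3
Reactants: 6 diisopropyl squarate
Product: 7 (±)-4-hydroxy-2,3-diisopropoxycyclobut-2-en-1-one
Conditions: LiAlH(OtBu)3 (1.05 equiv), THF, –20 °C; aq. KNaC4H4O6 (potassium sodium tartrate), 0 °C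
Reagents that add atoms: none
Why: 1,2-Hydride reduction of one of the two equivalent ketone carbonyls by the bulky, mild LiAlH(OtBu)3 should stop at the hydroxycyclobutenone because the remaining carbonyl is a deactivated vinylogous ester, the cold non-acidic work-up avoids acid-induced loss of isopropanol, and the new C4 stereocentre forms as a racemate that step 6 erases.

Step 4
Reactants: 7 (±)-4-hydroxy-2,3-diisopropoxycyclobut-2-en-1-one
Product: 9 (±)-4-chloro-2,3-diisopropoxycyclobut-2-en-1-one, via alkoxyphosphonium chloride 8 (not isolated)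
Conditions: PPh3, CCl4 (5 equiv), CH2Cl2, 0 °C to rt; filtered cold through a short pad, used at once
Reagents that add atoms: tetrachloromethane, ClC(Cl)(Cl)Cl
Why: Appel chlorination, in which chloride displaces the oxyphosphonium group of 8 at the carbonyl-activated C4 by SN2 substitution under neutral conditions that generate only chloroform and Ph3PO, so no acid is present to trigger ionisation towards C2, and the stereocentre stays racemic.

Step 5
Reactants: 9 (±)-4-chloro-2,3-diisopropoxycyclobut-2-en-1-one; 5 4-(trimethylstannyl)pent-4-en-1-yl stearate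
Product: 10 (±)-4-(2,3-diisopropoxy-4-oxocyclobut-2-en-1-yl)pent-4-en-1-yl stearate
Conditions: Pd2(dba)3 (2.5 mol %), tri(2-furyl)phosphine (10 mol %), dioxane, 40 °C; cold filtration through neutral alumina
Reagents that add atoms: none
Why: Stille coupling of a 4-chlorocyclobutenone, in which zerovalent palladium inserts into the C4–Cl bond that is both allylic and alpha to the carbonyl, the trimethylstannyl group and the weakly donating phosphine speed transmetalation of the alpha-branched alkenyl group, reductive elimination at the unsubstituted C4 terminus restores the conjugated vinylogous ester, and the neutral conditions at 40 °C spare the stearate and stay below the onset of ring opening, the racemic C4 centre being erased in the next step.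

Step 6
Reactants: 10 (±)-4-(2,3-diisopropoxy-4-oxocyclobut-2-en-1-yl)pent-4-en-1-yl stearate
Product: 13 3-(3-hydroxy-4,5-diisopropoxyphenyl)propyl stearate, via dienylketene 11 (not isolated), via cyclohexadienone 12 (not isolated)
Conditions: toluene (0.01 M, dry, degassed), 110 °C
Reagents that add atoms: none
Why: Heating opens the C1–C4 bond of 10 by conrotatory four-electron electrocyclic ring opening to a dienylketene, of which only isomer 11, with the alkenyl group rotated inward, can react further, while the outward isomer recloses to 10 and re-enters. In 11 the ketene carbon (arene C5) and the terminal methylene (arene C6) join by thermal disrotatory six-electron electrocyclisation, the only ring closure of the route and a six-membered one, to give cyclohexa-2,4-dienone 12, and tautomerisation of 12 to phenol 13 is irreversible and pulls the equilibria forward. The closest known reaction type is the thermal rearrangement of squarate-derived 4-alkenyl- and 4-arylcyclobutenones to phenols and hydroquinones through dienylketenes. No stereocentre is created and the racemic C4 centre of 10 is erased on aromatisation. The step needs closure to outrun ketene dimerisation and capture by nucleophiles, which high dilution in dry, degassed, nucleophile-free toluene secures, and it needs no regiocontrol because the connectivity of 10 fixes the chain meta to the new hydroxyl and leaves that hydroxyl, the former ketene oxygen on C5 in target numbering, as the only free phenol. The stearate and the two isopropyl ethers are inert to neutral thermolysis at 110 °C.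

Step 7
Reactants: 13 3-(3-hydroxy-4,5-diisopropoxyphenyl)propyl stearate
Product: 14 3-(3,4-diisopropoxy-5-methoxyphenyl)propyl stearate
Conditions: MeI, K2CO3, dry acetone, 50 °C
Reagents that add atoms: iodomethane, CI
Why: Williamson O-methylation of the only free phenol, under conditions to which the stearate and the isopropyl ethers are inert.

Step 8
Reactants: 14 3-(3,4-diisopropoxy-5-methoxyphenyl)propyl stearate
Product: 16 3-(3,4-dihydroxy-5-methoxyphenyl)propyl stearate (target), via cyclic chloroboronate 15 (not isolated)
Conditions: BCl3 (3 equiv), CH2Cl2, –40 to 0 °C; then H2O, 0 °C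
Reagents that add atoms: none
Why: Lewis acid ether cleavage in which BCl3 coordinates the ether oxygens and chloride removes the secondary isopropyl groups much faster than the methyl group, the two adjacent oxygens ending in cyclic chloroboronate 15 that water hydrolyses at work-up, while the aryl methyl ether and the alkyl stearate should survive at or below 0 °C.

**Compound list**

1 | pent-4-yn-1-ol | C#CCCCO | starting material
2 | (Z)-[5-hydroxy-2-(trimethylstannyl)pent-1-en-1-yl]copper (dimethyl sulfide ligand not drawn) | [Cu]/C=C(/CCCO)[Sn](C)(C)C | intermediate (not isolated)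
3 | 4-(trimethylstannyl)pent-4-en-1-ol | C=C(CCCO)[Sn](C)(C)C | intermediate
4 | stearoyl chloride (octadecanoyl chloride) | CCCCCCCCCCCCCCCCCC(=O)Cl | starting material
5 | 4-(trimethylstannyl)pent-4-en-1-yl stearate | CCCCCCCCCCCCCCCCCC(=O)OCCCC(=C)[Sn](C)(C)C | intermediate
6 | diisopropyl squarate (3,4-diisopropoxycyclobut-3-ene-1,2-dione) | CC(C)OC1=C(OC(C)C)C(=O)C1=O | starting material
7 | (±)-4-hydroxy-2,3-diisopropoxycyclobut-2-en-1-one (one enantiomer drawn) | CC(C)OC1=C(OC(C)C)[C@H](O)C1=O | intermediate
8 | (±)-[(2,3-diisopropoxy-4-oxocyclobut-2-en-1-yl)oxy]triphenylphosphonium chloride (one enantiomer drawn) | CC(C)OC1=C(OC(C)C)[C@H](O[P+](c2ccccc2)(c2ccccc2)c2ccccc2)C1=O.[Cl-] | intermediate (not isolated)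
9 | (±)-4-chloro-2,3-diisopropoxycyclobut-2-en-1-one (one enantiomer drawn) | CC(C)OC1=C(OC(C)C)[C@@H](Cl)C1=O | intermediate
10 | (±)-4-(2,3-diisopropoxy-4-oxocyclobut-2-en-1-yl)pent-4-en-1-yl stearate (one enantiomer drawn) | CCCCCCCCCCCCCCCCCC(=O)OCCCC(=C)[C@H]1C(=O)C(OC(C)C)=C1OC(C)C | intermediate
11 | (3E)-5-methylidene-1-oxo-2,3-diisopropoxyocta-1,3-dien-8-yl stearate (dienylketene; ketene-bearing C2 and alkenyl C5 cis across C3=C4) | CCCCCCCCCCCCCCCCCC(=O)OCCCC(=C)/C=C(/OC(C)C)C(OC(C)C)=C=O | intermediate (not isolated)
12 | 3-(3,4-diisopropoxy-5-oxocyclohexa-1,3-dien-1-yl)propyl stearate | CCCCCCCCCCCCCCCCCC(=O)OCCCC1=CC(OC(C)C)=C(OC(C)C)C(=O)C1 | intermediate (not isolated)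
13 | 3-(3-hydroxy-4,5-diisopropoxyphenyl)propyl stearate | CCCCCCCCCCCCCCCCCC(=O)OCCCc1cc(O)c(OC(C)C)c(OC(C)C)c1 | intermediate
14 | 3-(3,4-diisopropoxy-5-methoxyphenyl)propyl stearate | CCCCCCCCCCCCCCCCCC(=O)OCCCc1cc(OC)c(OC(C)C)c(OC(C)C)c1 | intermediate
15 | 3-(2-chloro-7-methoxy-1,3,2-benzodioxaborol-5-yl)propyl stearate | CCCCCCCCCCCCCCCCCC(=O)OCCCc1cc(OC)c2OB(Cl)Oc2c1 | intermediate (not isolated)
16 | 3-(3,4-dihydroxy-5-methoxyphenyl)propyl stearate | CCCCCCCCCCCCCCCCCC(=O)OCCCc1cc(O)c(O)c(OC)c1 | target

**Step count and risks**

Total step count: 8. Longest linear sequence: 6 steps (6 to 16 through steps 3 to 8; equally 1 to 16 through steps 1, 2 and 5 to 8).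

Steps most likely to fail:

1. Step 4. The activated C4–O bond of 8, or the C4–Cl bond of 9 once formed, may ionise with help from the isopropoxy group on C2. Chloride delivery to C2 and loss of an isopropyl group would then collapse the ring to a cyclobutene-1,2-dione. The fallback sets out from 7 and comes back at 10. Acetylation (Ac2O, pyridine, DMAP, CH2Cl2, 0 °C) gives (±)-2,3-diisopropoxy-4-oxocyclobut-2-en-1-yl acetate F1, which is less prone to ionise and is formed without chloride. F1 is then coupled with stannane 5 in the allylic acetate variant of the Stille coupling (Pd2(dba)3, tri(2-furyl)phosphine, LiCl, DMF, rt to 40 °C) to give 10, so that no free chloride has to be accumulated.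

2. Step 5. Transmetalation of the alpha-branched alkenyl group may be slow, so that decomposition of the chloride, protodestannylation, or premature ring opening of the product under palladium outruns the coupling. The fallback sets out from 5 and comes back at 10. Iododestannylation (I2, CH2Cl2, 0 °C) gives 4-iodopent-4-en-1-yl stearate F2. Insertion of highly activated zinc (from ZnCl2 and lithium naphthalenide, THF, rt) gives [5-(stearoyloxy)pent-1-en-2-yl]zinc iodide F3. Negishi coupling of F3 with chloride 9 (Pd(PPh3)4, THF, 0 °C to rt) gives 10. The zinc reagent tolerates the ester and transmetalates at a temperature where 9 and 10 should be stable.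

3. Step 6. Ring opening may proceed mainly by outward rotation of the alkenyl group, and the unproductive ketene may be drained by dimerisation or cycloaddition before it can reclose. A 1,5-hydrogen shift from the allylic methylene of the chain to the ketene carbon may also compete. The fallback sets out from 3 and 6 and comes back at 14. It keeps the squarate ring expansion but places an oxygen on C4 of the cyclobutenone, whose outward rotation forces the alkenyl group inward, and removes that oxygen afterwards.
   - Silylation of 3 (TBSCl, imidazole, DMF) gives tert-butyldimethyl{[4-(trimethylstannyl)pent-4-en-1-yl]oxy}silane F4.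
   - Tin–lithium exchange (MeLi, THF, –78 °C) gives [5-(tert-butyldimethylsilyloxy)pent-1-en-2-yl]lithium F5, which adds to one carbonyl of 6 and after aqueous NH4Cl gives (±)-4-hydroxy-4-[5-(tert-butyldimethylsilyloxy)pent-1-en-2-yl]-2,3-diisopropoxycyclobut-2-en-1-one F6.
   - TBSOTf and 2,6-lutidine (CH2Cl2, –78 °C) give the bis-silyl ether (±)-4-(tert-butyldimethylsilyloxy)-4-[5-(tert-butyldimethylsilyloxy)pent-1-en-2-yl]-2,3-diisopropoxycyclobut-2-en-1-one F7.
   - Thermolysis in toluene at 110 °C gives 4-(tert-butyldimethylsilyloxy)-5-[3-(tert-butyldimethylsilyloxy)propyl]-2,3-diisopropoxyphenol F8, with the free phenol again on the former ketene carbon.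
   - MeI and K2CO3 in acetone give tert-butyl{6-[3-(tert-butyldimethylsilyloxy)propyl]-2,3-diisopropoxy-4-methoxyphenoxy}dimethylsilane F9.
   - TBAF in THF removes both silyl groups to give 6-(3-hydroxypropyl)-2,3-diisopropoxy-4-methoxyphenol F10.
   - PhNTf2, Et3N and DMAP triflate the phenol selectively to give 6-(3-hydroxypropyl)-2,3-diisopropoxy-4-methoxyphenyl trifluoromethanesulfonate F11.
   - Reduction of the aryl triflate (Pd(OAc)2, dppf, HCO2H, Et3N, DMF, 80 °C) gives 3-(3,4-diisopropoxy-5-methoxyphenyl)propan-1-ol F12.
   - Acylation of F12 with 4 (pyridine, DMAP, CH2Cl2) gives 14, which enters step 8.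

**Further compounds**

F1 | step 4 | (±)-2,3-diisopropoxy-4-oxocyclobut-2-en-1-yl acetate (one enantiomer drawn) | CC(=O)O[C@H]1C(=O)C(OC(C)C)=C1OC(C)C
F2 | step 5 | 4-iodopent-4-en-1-yl stearate | CCCCCCCCCCCCCCCCCC(=O)OCCCC(=C)I
F3 | step 5 | [5-(stearoyloxy)pent-1-en-2-yl]zinc iodide | CCCCCCCCCCCCCCCCCC(=O)OCCCC(=C)[Zn]I
F4 | step 6 | tert-butyldimethyl{[4-(trimethylstannyl)pent-4-en-1-yl]oxy}silane | C=C(CCCO[Si](C)(C)C(C)(C)C)[Sn](C)(C)C
F5 | step 6 | [5-(tert-butyldimethylsilyloxy)pent-1-en-2-yl]lithium | [Li]C(=C)CCCO[Si](C)(C)C(C)(C)C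
F6 | step 6 | (±)-4-hydroxy-4-[5-(tert-butyldimethylsilyloxy)pent-1-en-2-yl]-2,3-diisopropoxycyclobut-2-en-1-one (one enantiomer drawn) | CC(C)OC1=C(OC(C)C)[C@](O)(C(=C)CCCO[Si](C)(C)C(C)(C)C)C1=O
F7 | step 6 | (±)-4-(tert-butyldimethylsilyloxy)-4-[5-(tert-butyldimethylsilyloxy)pent-1-en-2-yl]-2,3-diisopropoxycyclobut-2-en-1-one (one enantiomer drawn) | CC(C)OC1=C(OC(C)C)[C@](O[Si](C)(C)C(C)(C)C)(C(=C)CCCO[Si](C)(C)C(C)(C)C)C1=O
F8 | step 6 | 4-(tert-butyldimethylsilyloxy)-5-[3-(tert-butyldimethylsilyloxy)propyl]-2,3-diisopropoxyphenol | CC(C)Oc1c(O)cc(CCCO[Si](C)(C)C(C)(C)C)c(O[Si](C)(C)C(C)(C)C)c1OC(C)C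
F9 | step 6 | tert-butyl{6-[3-(tert-butyldimethylsilyloxy)propyl]-2,3-diisopropoxy-4-methoxyphenoxy}dimethylsilane | CC(C)Oc1c(OC)cc(CCCO[Si](C)(C)C(C)(C)C)c(O[Si](C)(C)C(C)(C)C)c1OC(C)C
F10 | step 6 | 6-(3-hydroxypropyl)-2,3-diisopropoxy-4-methoxyphenol | CC(C)Oc1c(OC)cc(CCCO)c(O)c1OC(C)C
F11 | step 6 | 6-(3-hydroxypropyl)-2,3-diisopropoxy-4-methoxyphenyl trifluoromethanesulfonate | CC(C)Oc1c(OC)cc(CCCO)c(OS(=O)(=O)C(F)(F)F)c1OC(C)C
F12 | step 6 | 3-(3,4-diisopropoxy-5-methoxyphenyl)propan-1-ol | CC(C)Oc1c(OC)cc(CCCO)cc1OC(C)C
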